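**Plan**

- Rings are lettered A (2,4,6-trihydroxyphenoxy end) to E (3,4,5-trihydroxyphenoxy end); ring A is numbered with C1 as the carbon bearing the ether oxygen to ring B.
- Retrosynthesis: the ten O–CH3 bonds and the two C–CO2Me bonds on ring A are cut first, then ring A itself at C2–C3 and C6–C5, then the malonate O–CH bond, then the diaryl ether bonds B–C, C–D and D–E in turn.
- Enabling feature: in ring A, C1 lies between the hydroxyl-bearing C2 and C6, which is the central carbon and the two ester carbons of an aryloxymalonate, while C3–C4(OH)–C5 is the CH2–CO–CH2 unit of a 3-oxopentanedioate.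
- Forward: rings E and D are joined by Chan–Lam arylation, rings C and B are added by copper-catalysed Ullmann couplings of bromobenzaldehydes, and each formyl group is converted into the next phenol by Baeyer–Villiger oxidation; the ring B phenol is then alkylated with chloromalonate.
- Ring A is the only ring constructed and it is closed last; ester removal and BBr3 demethylation finish the route.
- Stereochemistry: the target has no stereocentre, so nothing has to be set.

Key step: step 9

Remark: the target is treated as the achiral constitution of the SMILES, with freely rotating diaryl ether bonds. Compounds 1, 2, 6, 11, 15 and 17 are taken as purchased. In names below, Ar = 3-{2-[3,5-dimethoxy-4-(3,4,5-trimethoxyphenoxy)phenoxy]-3,4,5-trimethoxyphenoxy}-4,5-dimethoxyphenyl, the permethylated ring B–E tetramer bonded through ring B C1.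

**Route**

Step 1
Reactants: 1 syringaldehyde (4-hydroxy-3,5-dimethoxybenzaldehyde); 2 3,4,5-trimethoxyphenylboronic acid
Product: 3 3,5-dimethoxy-4-(3,4,5-trimethoxyphenoxy)benzaldehyde
Conditions: Cu(OAc)2 (1 equiv), pyridine, 4 Å MS, O2 (balloon), CH2Cl2, rt
Reagents that add atoms: none
Why: Chan–Lam oxidative O-arylation, in which the acidic phenol binds divalent copper, the electron-rich arylboronic acid transmetalates and C–O reductive elimination (O2 as terminal oxidant) should form the ring D–O–ring E bond at room temperature despite the two flanking methoxy groups, the aldehyde being inert.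

Step 2
Reactants: 3 3,5-dimethoxy-4-(3,4,5-trimethoxyphenoxy)benzaldehyde
Product: 5 3,5-dimethoxy-4-(3,4,5-trimethoxyphenoxy)phenol, via aryl formate 4 (not isolated)
Conditions: mCPBA, CH2Cl2, 0 °C to rt; aq. NaHCO3 wash; then K2CO3 (cat.), MeOH, rt
Reagents that add atoms: mCPBA (3-chloroperoxybenzoic acid), OOC(=O)c1cccc(Cl)c1
Why: Baeyer–Villiger oxidation in which the electron-rich, para-aryloxy-substituted aryl group migrates in preference to hydride to give the aryl formate, which catalytic methoxide transesterifies to free the ring D phenol.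

Step 3
Reactants: 6 3,4,5-trimethoxybenzaldehyde
Product: 7 2-bromo-3,4,5-trimethoxybenzaldehyde
Conditions: NBS, CHCl3, reflux
Reagents that add atoms: N-bromosuccinimide, O=C1CCC(=O)N1Br
Why: Electrophilic aromatic bromination at one of the two equivalent free positions, each activated by ortho and para methoxy groups, so that only one monobromide can form and the deactivated product should resist a second bromination.

Step 4
Reactants: 5 3,5-dimethoxy-4-(3,4,5-trimethoxyphenoxy)phenol; 7 2-bromo-3,4,5-trimethoxybenzaldehyde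
Product: 8 2-[3,5-dimethoxy-4-(3,4,5-trimethoxyphenoxy)phenoxy]-3,4,5-trimethoxybenzaldehyde
Conditions: CuI (10 mol%), picolinic acid (20 mol%), K3PO4, DMSO, 90 °C
Reagents that add atoms: none
Why: Ullmann-type copper-catalysed diaryl ether synthesis in which the ortho-formyl group speeds oxidative addition of the C–Br bond to the monovalent copper phenoxide and the nucleophile 5 carries no ortho substituent.

Step 5
Reactants: 8 2-[3,5-dimethoxy-4-(3,4,5-trimethoxyphenoxy)phenoxy]-3,4,5-trimethoxybenzaldehyde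
Product: 10 2-[3,5-dimethoxy-4-(3,4,5-trimethoxyphenoxy)phenoxy]-3,4,5-trimethoxyphenol, via aryl formate 9 (not isolated)
Conditions: mCPBA, CH2Cl2, 0 °C to rt; aq. NaHCO3 wash; then K2CO3 (cat.), MeOH, rt
Reagents that add atoms: mCPBA (3-chloroperoxybenzoic acid), OOC(=O)c1cccc(Cl)c1
Why: Baeyer–Villiger oxidation in which the aryl group, made electron-rich by its ortho-aryloxy and para-methoxy substituents, migrates to oxygen, and methanolysis of the formate uncovers the ring C phenol next to the ring D ether.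

Step 6
Reactants: 10 2-[3,5-dimethoxy-4-(3,4,5-trimethoxyphenoxy)phenoxy]-3,4,5-trimethoxyphenol; 11 3-bromo-4,5-dimethoxybenzaldehyde
Product: 12 3-{2-[3,5-dimethoxy-4-(3,4,5-trimethoxyphenoxy)phenoxy]-3,4,5-trimethoxyphenoxy}-4,5-dimethoxybenzaldehyde (Ar–CHO)
Conditions: CuI (10 mol%), picolinic acid (20 mol%), K3PO4, DMSO, 100 °C
Reagents that add atoms: none
Why: Ullmann-type diaryl ether coupling under the CuI–picolinic acid system suited to ortho-substituted partners; the non-enolisable aldehyde should tolerate K3PO4 and places the future ring B hydroxyl meta to the new ether.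

Step 7
Reactants: 12 Ar–CHO
Product: 14 3-{2-[3,5-dimethoxy-4-(3,4,5-trimethoxyphenoxy)phenoxy]-3,4,5-trimethoxyphenoxy}-4,5-dimethoxyphenol (Ar–OH), via aryl formate 13 (not isolated)
Conditions: mCPBA, CH2Cl2, 0 °C to rt; aq. NaHCO3 wash; then K2CO3 (cat.), MeOH, rt
Reagents that add atoms: mCPBA (3-chloroperoxybenzoic acid), OOC(=O)c1cccc(Cl)c1
Why: Baeyer–Villiger oxidation of a 3,4,5-trioxygenated benzaldehyde, a substrate class in which aryl migration is reliable, followed by formate methanolysis to the ring B phenol.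

Step 8
Reactants: 14 Ar–OH; 15 dimethyl chloromalonate
Product: 16 dimethyl 2-(ArO)malonate
Conditions: K2CO3, acetone, reflux
Reagents that add atoms: none
Why: Williamson ether synthesis by SN2 displacement of chloride at the doubly ester-activated carbon, the chloride being preferred to the bromide to avoid halogen transfer to the electron-rich phenoxide ring.

Step 9
Reactants: 16 dimethyl 2-(ArO)malonate; 17 dimethyl 3-oxopentanedioate
Product: 19 dimethyl 2,4,6-trihydroxy-5-(ArO)benzene-1,3-dicarboxylate, via acyclic Claisen adduct 18 (not isolated)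
Conditions: 17 (3 equiv), NaOMe (5 equiv), MeOH, rt; add 16; then toluene, 110 °C with distillation of MeOH; 1 M HCl
Reagents that add atoms: none
Why: Proposed new method: NaOMe turns 17 into its sodium enolate, whose methylene carbon attacks one ester carbonyl of 16 (crossed Claisen acylation) to give the acyclic adduct 18 as a stabilised enolate; deprotonation of the second methylene and attack on the remaining malonate ester closes ring A by a Dieckmann acylation (6-exo-trig), and the cyclohexane-1,3,5-trione so formed tautomerises to the aromatic triol, which leaves all equilibria as its sodium phenoxide. The closest known reaction type is the alkoxide-mediated condensation of dialkyl malonates with dialkyl 3-oxopentanedioates to phloroglucinol dicarboxylates, and aryloxymalonates are established 1,3-dielectrophiles toward amidines under NaOMe, but a 2-aryloxymalonate has not been shown in the carbocyclic version. No stereocentre is formed. The step needs cross- over self-condensation and C- over O-acylation: 17 is fully enolised before 16 is added, which masks its own ketone and esters as electrophiles, and it is used in excess, while enol esters from O-acylation are cleaved again by methoxide, so material should funnel to the one product that can aromatise. Both partners are symmetric, so only one constitution is possible, and methyl esters matched to methoxide make ester exchange invisible. The aryloxy group raises the electrophilicity of the malonate carbonyls by induction, which should offset the partial deprotonation of 16.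

Step 10
Reactants: 19 dimethyl 2,4,6-trihydroxy-5-(ArO)benzene-1,3-dicarboxylate
Product: 21 2-(ArO)benzene-1,3,5-triol, via diacid 20 (not isolated)
Conditions: KOH, H2O/dioxane (degassed, Ar), 90 °C; then aq. HCl to pH 1, 60 °C
Reagents that add atoms: none
Why: Ester saponification followed by decarboxylation of the 2,4,6-trihydroxybenzoic acid units, which on acidification should lose CO2 readily through their ring-protonated β-keto acid tautomers, while aryl methyl ethers and diaryl ethers are inert to aqueous base.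

Step 11
Reactants: 21 2-(ArO)benzene-1,3,5-triol
Product: 22 2-[3-[2-[3,5-dihydroxy-4-(3,4,5-trihydroxyphenoxy)phenoxy]-3,4,5-trihydroxyphenoxy]-4,5-dihydroxyphenoxy]benzene-1,3,5-triol (CNP0228612.0)
Conditions: BBr3 (excess), CH2Cl2, −78 °C to rt, Ar; then H2O, 0 °C
Reagents that add atoms: none
Why: BBr3 cleavage of aryl methyl ethers, in which boron coordinates each methoxy oxygen and bromide removes the methyl group by SN2, whereas the diaryl ether bonds offer no carbon open to such attack and should persist.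

**Compound list**

1 | syringaldehyde (4-hydroxy-3,5-dimethoxybenzaldehyde) | COc1cc(C=O)cc(OC)c1O | starting material
2 | 3,4,5-trimethoxyphenylboronic acid | COc1cc(B(O)O)cc(OC)c1OC | starting material
3 | 3,5-dimethoxy-4-(3,4,5-trimethoxyphenoxy)benzaldehyde | COc1cc(C=O)cc(OC)c1Oc2cc(OC)c(OC)c(OC)c2 | intermediate
4 | 3,5-dimethoxy-4-(3,4,5-trimethoxyphenoxy)phenyl formate | COc1cc(OC=O)cc(OC)c1Oc2cc(OC)c(OC)c(OC)c2 | intermediate
5 | 3,5-dimethoxy-4-(3,4,5-trimethoxyphenoxy)phenol | COc1cc(O)cc(OC)c1Oc2cc(OC)c(OC)c(OC)c2 | intermediate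
6 | 3,4,5-trimethoxybenzaldehyde | COc1cc(C=O)cc(OC)c1OC | starting material
7 | 2-bromo-3,4,5-trimethoxybenzaldehyde | COc1cc(C=O)c(Br)c(OC)c1OC | intermediate
8 | 2-[3,5-dimethoxy-4-(3,4,5-trimethoxyphenoxy)phenoxy]-3,4,5-trimethoxybenzaldehyde | COc1cc(C=O)c(Oc2cc(OC)c(Oc3cc(OC)c(OC)c(OC)c3)c(OC)c2)c(OC)c1OC | intermediate
9 | 2-[3,5-dimethoxy-4-(3,4,5-trimethoxyphenoxy)phenoxy]-3,4,5-trimethoxyphenyl formate | COc1cc(OC=O)c(Oc2cc(OC)c(Oc3cc(OC)c(OC)c(OC)c3)c(OC)c2)c(OC)c1OC | intermediate
10 | 2-[3,5-dimethoxy-4-(3,4,5-trimethoxyphenoxy)phenoxy]-3,4,5-trimethoxyphenol | COc1cc(O)c(Oc2cc(OC)c(Oc3cc(OC)c(OC)c(OC)c3)c(OC)c2)c(OC)c1OC | intermediate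
11 | 3-bromo-4,5-dimethoxybenzaldehyde | COc1cc(C=O)cc(Br)c1OC | starting material
12 | 3-{2-[3,5-dimethoxy-4-(3,4,5-trimethoxyphenoxy)phenoxy]-3,4,5-trimethoxyphenoxy}-4,5-dimethoxybenzaldehyde | COc1cc(C=O)cc(Oc2cc(OC)c(OC)c(OC)c2Oc3cc(OC)c(Oc4cc(OC)c(OC)c(OC)c4)c(OC)c3)c1OC | intermediate
13 | 3-{2-[3,5-dimethoxy-4-(3,4,5-trimethoxyphenoxy)phenoxy]-3,4,5-trimethoxyphenoxy}-4,5-dimethoxyphenyl formate | COc1cc(OC=O)cc(Oc2cc(OC)c(OC)c(OC)c2Oc3cc(OC)c(Oc4cc(OC)c(OC)c(OC)c4)c(OC)c3)c1OC | intermediate
14 | 3-{2-[3,5-dimethoxy-4-(3,4,5-trimethoxyphenoxy)phenoxy]-3,4,5-trimethoxyphenoxy}-4,5-dimethoxyphenol | COc1cc(O)cc(Oc2cc(OC)c(OC)c(OC)c2Oc3cc(OC)c(Oc4cc(OC)c(OC)c(OC)c4)c(OC)c3)c1OC | intermediate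
15 | dimethyl chloromalonate (dimethyl 2-chloropropanedioate) | COC(=O)C(Cl)C(=O)OC | starting material
16 | dimethyl 2-(3-{2-[3,5-dimethoxy-4-(3,4,5-trimethoxyphenoxy)phenoxy]-3,4,5-trimethoxyphenoxy}-4,5-dimethoxyphenoxy)malonate | COC(=O)C(Oc1cc(OC)c(OC)c(Oc2cc(OC)c(OC)c(OC)c2Oc3cc(OC)c(Oc4cc(OC)c(OC)c(OC)c4)c(OC)c3)c1)C(=O)OC | intermediate
17 | dimethyl 3-oxopentanedioate | COC(=O)CC(=O)CC(=O)OC | starting material
18 | dimethyl 2-[2-(ArO)-3-methoxy-3-oxopropanoyl]-3-oxopentanedioate (acyclic Claisen adduct) | COC(=O)CC(=O)C(C(=O)OC)C(=O)C(Oc1cc(OC)c(OC)c(Oc2cc(OC)c(OC)c(OC)c2Oc3cc(OC)c(Oc4cc(OC)c(OC)c(OC)c4)c(OC)c3)c1)C(=O)OC | intermediate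
19 | dimethyl 2,4,6-trihydroxy-5-(ArO)benzene-1,3-dicarboxylate | COC(=O)c1c(O)c(C(=O)OC)c(O)c(Oc2cc(OC)c(OC)c(Oc3cc(OC)c(OC)c(OC)c3Oc4cc(OC)c(Oc5cc(OC)c(OC)c(OC)c5)c(OC)c4)c2)c1O | intermediate
20 | 2,4,6-trihydroxy-5-(ArO)benzene-1,3-dicarboxylic acid | OC(=O)c1c(O)c(C(=O)O)c(O)c(Oc2cc(OC)c(OC)c(Oc3cc(OC)c(OC)c(OC)c3Oc4cc(OC)c(Oc5cc(OC)c(OC)c(OC)c5)c(OC)c4)c2)c1O | intermediate
21 | 2-(ArO)benzene-1,3,5-triol (decamethyl ether of the target) | Oc1cc(O)c(Oc2cc(OC)c(OC)c(Oc3cc(OC)c(OC)c(OC)c3Oc4cc(OC)c(Oc5cc(OC)c(OC)c(OC)c5)c(OC)c4)c2)c(O)c1 | intermediate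
22 | 2-[3-[2-[3,5-dihydroxy-4-(3,4,5-trihydroxyphenoxy)phenoxy]-3,4,5-trihydroxyphenoxy]-4,5-dihydroxyphenoxy]benzene-1,3,5-triol (CNP0228612.0) | Oc1cc(O)c(Oc2cc(O)c(O)c(Oc3cc(O)c(O)c(O)c3Oc3cc(O)c(Oc4cc(O)c(O)c(O)c4)c(O)c3)c2)c(O)c1 | target

**Totals**

Total step count: 11. Longest linear sequence: 10 steps (steps 1, 2 and 4 to 11); step 3 is a one-step branch.

**Steps most likely to fail**

1. Step 9 (ring A benzannulation). The crossed Claisen acylation may lose to self-condensation of the ketodiester, the sequence may stall at the acyclic stage, or methoxide may strip a methoxycarbonyl group from the malonate before the ring closes. The fallback sets out from phenol 14 and attaches ring A as a preformed arene, repeating the chemistry of steps 1 and 2. Triflation (Tf2O, pyridine, CH2Cl2, 0 °C) should give the aryl triflate F1. Palladium-catalysed borylation (Pd(OAc)2, XPhos, B2(OH)4, KOAc, EtOH, 80 °C) should convert it into the boronic acid F2. Chan–Lam coupling of F2 with syringaldehyde 1 (Cu(OAc)2, pyridine, 4 Å MS, O2, CH2Cl2) should give the pentamer aldehyde F3, in which ring A is a 4-formyl-2,6-dimethoxyphenoxy group. Baeyer–Villiger oxidation (mCPBA, CH2Cl2) should lead to the aryl formate F4, and methanolysis (K2CO3, MeOH) to the dodecamethyl ether phenol F5. BBr3 in CH2Cl2 then cleaves all twelve methyl ethers, so the fallback comes back to the route at the target 22.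

2. Step 6 (ring B–ring C Ullmann coupling). C–O bond formation between an ortho-aryloxy phenol and an ortho-methoxy, electron-rich aryl bromide may be slow enough that reductive debromination or loss of the aldehyde outruns coupling. The fallback sets out from phenol 10 and introduces ring B without its hydroxyl group. Chan–Lam arylation with 2,3-dimethoxyphenylboronic acid (Cu(OAc)2, pyridine, 4 Å MS, O2, CH2Cl2) should give the 2,3-dimethoxyphenyl ether F6. Iridium-catalysed C–H borylation ([Ir(OMe)(cod)]2, 4,4'-di-tert-butyl-2,2'-bipyridine, B2pin2, THF, 80 °C) should then strike ring B C5, the only C–H bond in the molecule without an ortho substituent, to give the pinacol boronate F7. Oxidation (H2O2, NaOH, THF/H2O, 0 °C) turns the C–B bond into the hydroxyl group, and the fallback comes back to the route at phenol 14.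

3. Step 11 (tenfold demethylation). Cleavage may stop short at the methyl ethers flanked on both sides, and the free tridecahydroxy compound may oxidise in air during aqueous work-up and chromatography. The fallback sets out from 21. After BBr3 treatment and quench, the crude polyphenol is not purified but acetylated at once (Ac2O, pyridine, DMAP, rt) to the tridecaacetate F8, which is stable and can be purified on silica gel and separated from partially methylated material. Acid-catalysed methanolysis (acetyl chloride (cat.) in MeOH, rt, Ar) avoids phenoxide formation and brings the route back at the target 22.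

**Further compounds**

F1 | step 9 | 3-{2-[3,5-dimethoxy-4-(3,4,5-trimethoxyphenoxy)phenoxy]-3,4,5-trimethoxyphenoxy}-4,5-dimethoxyphenyl trifluoromethanesulfonate | COc1cc(OS(=O)(=O)C(F)(F)F)cc(Oc2cc(OC)c(OC)c(OC)c2Oc3cc(OC)c(Oc4cc(OC)c(OC)c(OC)c4)c(OC)c3)c1OC
F2 | step 9 | (3-{2-[3,5-dimethoxy-4-(3,4,5-trimethoxyphenoxy)phenoxy]-3,4,5-trimethoxyphenoxy}-4,5-dimethoxyphenyl)boronic acid | COc1cc(B(O)O)cc(Oc2cc(OC)c(OC)c(OC)c2Oc3cc(OC)c(Oc4cc(OC)c(OC)c(OC)c4)c(OC)c3)c1OC
F3 | step 9 | 4-(ArO)-3,5-dimethoxybenzaldehyde (pentamer aldehyde) | COc1cc(C=O)cc(OC)c1Oc2cc(OC)c(OC)c(Oc3cc(OC)c(OC)c(OC)c3Oc4cc(OC)c(Oc5cc(OC)c(OC)c(OC)c5)c(OC)c4)c2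
F4 | step 9 | 4-(ArO)-3,5-dimethoxyphenyl formate | COc1cc(OC=O)cc(OC)c1Oc2cc(OC)c(OC)c(Oc3cc(OC)c(OC)c(OC)c3Oc4cc(OC)c(Oc5cc(OC)c(OC)c(OC)c5)c(OC)c4)c2
F5 | step 9 | 4-(ArO)-3,5-dimethoxyphenol (dodecamethyl ether phenol) | COc1cc(O)cc(OC)c1Oc2cc(OC)c(OC)c(Oc3cc(OC)c(OC)c(OC)c3Oc4cc(OC)c(Oc5cc(OC)c(OC)c(OC)c5)c(OC)c4)c2
F6 | step 6 | 1-(2,3-dimethoxyphenoxy)-2-[3,5-dimethoxy-4-(3,4,5-trimethoxyphenoxy)phenoxy]-3,4,5-trimethoxybenzene | COc1cccc(Oc2cc(OC)c(OC)c(OC)c2Oc3cc(OC)c(Oc4cc(OC)c(OC)c(OC)c4)c(OC)c3)c1OC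
F7 | step 6 | 2-(3-{2-[3,5-dimethoxy-4-(3,4,5-trimethoxyphenoxy)phenoxy]-3,4,5-trimethoxyphenoxy}-4,5-dimethoxyphenyl)-4,4,5,5-tetramethyl-1,3,2-dioxaborolane | COc1cc(B5OC(C)(C)C(C)(C)O5)cc(Oc2cc(OC)c(OC)c(OC)c2Oc3cc(OC)c(Oc4cc(OC)c(OC)c(OC)c4)c(OC)c3)c1OC
F8 | step 11 | tridecaacetate of the target (all thirteen hydroxyl groups as acetates) | CC(=O)Oc1cc(OC(C)=O)c(Oc2cc(OC(C)=O)c(OC(C)=O)c(Oc3cc(OC(C)=O)c(OC(C)=O)c(OC(C)=O)c3Oc4cc(OC(C)=O)c(Oc5cc(OC(C)=O)c(OC(C)=O)c(OC(C)=O)c5)c(OC(C)=O)c4)c2)c(OC(C)=O)c1
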